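Ring A (the benzo ring) of the benzofuran is assembled, not bought: it is cut at C4–C5 and C6–C7. C3a, C7a, C4 and C7 come from C5, C4, C6 and C3 of a 2-pyrone that already carries the ester carbon destined to become C3 and, on its 4-oxygen (future O1), the whole ring B benzyl unit; C5 with its prenyl chain and C6 with its oxygen come from a siloxyalkyne. One cycloaddition with loss of CO2 therefore delivers a benzoate in which all four ring A substituents are in place, and the furan ring is then closed by a carbanion acylation between the benzylic carbon and the ester.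

Key step: step 7

Remark: the target is achiral, so no stereocentre has to be set; the only stereogenic species (adduct 14, and F6, F7, F9 in the fallbacks) are racemic and transient.

Remark on protecting groups: ring B carries a MOM ether, which is inert to the carbanion step and can assist it by coordination. Ring A carries the triisopropylsilyl ether delivered by the alkyne. The acetal is removed before the silyl ether, so the phenol beside the prenyl group is never free in acid and cannot close to a chroman.

Step 1
Reactants: 1 dimethyl 3-oxopentanedioate; 2 trimethyl orthoformate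
Product: 4 methyl 4-hydroxy-2-oxo-2H-pyran-5-carboxylate, via methoxymethylidene diester 3 (not isolated)
Conditions: Ac2O, 120 °C; evaporate; then 1 M aq HCl, 0 °C → rt
Reagents that add atoms: water, O
Why: Orthoester condensation at the active methylene gives the methoxymethylidene diester, and aqueous acid unmasks the formyl enol, which lactonises onto the distal ester to give the 4-hydroxy-2-pyrone (Claisen-type condensation followed by enol lactonisation).

Step 2
Reactants: 5 2-hydroxy-4-methoxybenzaldehyde
Product: 6 4-methoxy-2-(methoxymethoxy)benzaldehyde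
Conditions: MOMCl, iPr2NEt, CH2Cl2, 0 °C → rt
Reagents that add atoms: chloromethyl methyl ether (MOMCl), COCCl
Why: Williamson-type O-alkylation of the phenol with a reactive α-chloro ether should protect the chelated hydroxyl cleanly as its acetal.

Step 3
Reactants: 6 4-methoxy-2-(methoxymethoxy)benzaldehyde
Product: 7 [4-methoxy-2-(methoxymethoxy)phenyl]methanol
Conditions: NaBH4, MeOH, 0 °C
Reagents that add atoms: none
Why: Borohydride reduction of an aryl aldehyde to the benzyl alcohol leaves the acetal and the aryl ether untouched.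

Step 4
Reactants: 4 methyl 4-hydroxy-2-oxo-2H-pyran-5-carboxylate; 7 [4-methoxy-2-(methoxymethoxy)phenyl]methanol
Product: 8 methyl 4-{[4-methoxy-2-(methoxymethoxy)phenyl]methoxy}-2-oxo-2H-pyran-5-carboxylate
Conditions: PPh3, DIAD, THF, 0 °C → rt
Reagents that add atoms: none
Why: Mitsunobu etherification, in which the acidic 4-hydroxy-2-pyrone is alkylated on its 4-oxygen under neutral redox conditions, avoiding the unstable 2,4-dioxygenated benzyl halide that a base-mediated alkylation would need.

Step 5
Reactants: 9 prenyl bromide (1-bromo-3-methylbut-2-ene)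
Product: 10 5-methylhex-4-en-1-yne
Conditions: HC≡CMgBr (excess), CuCl (5 mol %), THF, 0 °C → rt; isolate by distillation
Reagents that add atoms: ethynylmagnesium bromide, C#C[Mg]Br
Why: CuCl-catalysed coupling of an alkynyl Grignard reagent with a primary allylic bromide (allylic substitution) should give the skipped enyne, attack at the unhindered CH2 terminus being preferred over the fully substituted γ-carbon.

Step 6
Reactants: 10 5-methylhex-4-en-1-yne
Product: 13 triisopropyl[(5-methylhex-4-en-1-yn-1-yl)oxy]silane, via lithium acetylide 11 (not isolated), via lithium ynolate 12 (not isolated)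
Conditions: LiN(SiMe3)2, THF, −78 °C; t-BuOOLi (from t-BuOOH and LiN(SiMe3)2), −78 → 0 °C; then iPr3SiOTf, −78 → 0 °C
Reagents that add atoms: tert-butyl hydroperoxide, CC(C)(C)OO; triisopropylsilyl trifluoromethanesulfonate, CC(C)[Si](OS(=O)(=O)C(F)(F)F)(C(C)C)C(C)C
Why: Oxidation of a lithium acetylide by lithium tert-butyl peroxide (electrophilic oxygen transfer) gives the lithium ynolate, which the bulky silyl triflate traps on oxygen, while the silazide base is too weak to touch the doubly activated CH2 of the skipped enyne.

Step 7
Reactants: 8 methyl 4-{[4-methoxy-2-(methoxymethoxy)phenyl]methoxy}-2-oxo-2H-pyran-5-carboxylate; 13 triisopropyl[(5-methylhex-4-en-1-yn-1-yl)oxy]silane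
Product: 15 methyl 2-{[4-methoxy-2-(methoxymethoxy)phenyl]methoxy}-5-(3-methylbut-2-enyl)-4-(triisopropylsilyloxy)benzoate, via bicyclic lactone adduct 14 (not isolated)
Conditions: 13 (2.5 equiv), 2,6-di-tert-butyl-4-methylpyridine (5 mol %), PhMe, 110 °C, sealed tube
Reagents that add atoms: none
Why: Proposed new method: the alkyne carbon bearing the prenyl CH2 is the nucleophilic end of the ynol ether and pyrone C6, activated by both the lactone and the C5 ester, is the electrophilic end of the diene, so an asynchronous inverse-demand [4+2] addition across pyrone C3/C6 is expected, and the resulting 2-oxabicyclo[2.2.2]octadienone 14 then expels CO2 by retro-[4+2], which makes the sequence irreversible. The closest known reactions are the cycloaddition–decarboxylation of ester-activated 2-pyrones with ynamines and alkoxyalkynes, and the thermal cycloadditions of triisopropylsiloxyalkynes with ketenes, which show that such ynol ethers tolerate heating. Ring A is closed by an intermolecular [4+2] cycloaddition that forms two C–C bonds (C4–C5 and C6–C7 in benzofuran numbering), followed by cycloreversion. No stereocentre survives, because the two bridgehead centres of racemic 14 become aromatic carbons. The step needs regioselectivity (prenyl-bearing carbon to pyrone C6, siloxy carbon to pyrone C3), which the matched polarisation of the two partners should secure, and chemoselectivity over [2+2] addition to the C5=C6 enoate, favoured because the negative charge developing in the pyrone is delocalised to C3, where the six-membered closure takes place. The hindered pyridine only scavenges traces of acid that could ionise the electron-rich benzylic C–O bond of 8 or hydrolyse 13.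

Step 8
Reactants: 15 methyl 2-{[4-methoxy-2-(methoxymethoxy)phenyl]methoxy}-5-(3-methylbut-2-enyl)-4-(triisopropylsilyloxy)benzoate
Product: 17 3-methoxy-2-[4-methoxy-2-(methoxymethoxy)phenyl]-5-(3-methylbut-2-enyl)-6-(triisopropylsilyloxy)-1-benzofuran, via lithium benzofuran-3-olate 16 (not isolated)
Conditions: LiN(iPr)2 (2.5 equiv), THF, −78 → −20 °C; then DMPU, Me2SO4, −20 °C → rt
Reagents that add atoms: dimethyl sulfate, COS(=O)(=O)OC
Why: The amide base should remove a proton from the benzylic, oxygen-bearing and MOM-coordinated OCH2 group, the carbanion acylates on the neighbouring ester (Dieckmann-type 5-exo-trig closure, the ester counterpart of benzyl-ether carbanion closures onto ortho carbonyl groups), and the aromatic benzofuran-3-olate formed is methylated on oxygen by the hard electrophile in the presence of DMPU.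

Step 9
Reactants: 17 3-methoxy-2-[4-methoxy-2-(methoxymethoxy)phenyl]-5-(3-methylbut-2-enyl)-6-(triisopropylsilyloxy)-1-benzofuran
Product: 18 5-methoxy-2-[3-methoxy-5-(3-methylbut-2-enyl)-6-(triisopropylsilyloxy)-1-benzofuran-2-yl]phenol
Conditions: conc. HCl (cat.), MeOH, 40 °C
Reagents that add atoms: none
Why: Acid-catalysed acetal exchange removes the MOM group while the aryl silyl ether stays on, so the phenol beside the prenyl group cannot cyclise, and methanol as solvent makes any exchange at the 3-methoxy enol ether degenerate.

Step 10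
Reactants: 18 5-methoxy-2-[3-methoxy-5-(3-methylbut-2-enyl)-6-(triisopropylsilyloxy)-1-benzofuran-2-yl]phenol
Product: 19 2-(2-hydroxy-4-methoxyphenyl)-3-methoxy-5-(3-methylbut-2-enyl)-1-benzofuran-6-ol
Conditions: Bu4NF, AcOH, THF, 0 °C → rt
Reagents that add atoms: none
Why: Fluoride-induced cleavage of the aryl silyl ether, buffered with acetic acid so that the electron-rich phenols are not left as air-sensitive phenoxides, should release the target without touching the prenyl group or the enol ether.

Compound list
1 | dimethyl 3-oxopentanedioate | COC(=O)CC(=O)CC(=O)OC | starting material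
2 | trimethyl orthoformate | COC(OC)OC | starting material
3 | dimethyl 2-(methoxymethylidene)-3-oxopentanedioate (alkene isomer mixture, formed in the flask) | COC=C(C(=O)OC)C(=O)CC(=O)OC | intermediate
4 | methyl 4-hydroxy-2-oxo-2H-pyran-5-carboxylate | COC(=O)C1=COC(=O)C=C1O | intermediate
5 | 2-hydroxy-4-methoxybenzaldehyde | COc1ccc(C=O)c(O)c1 | starting material
6 | 4-methoxy-2-(methoxymethoxy)benzaldehyde | COCOc1cc(OC)ccc1C=O | intermediate
7 | [4-methoxy-2-(methoxymethoxy)phenyl]methanol | COCOc1cc(OC)ccc1CO | intermediate
8 | methyl 4-{[4-methoxy-2-(methoxymethoxy)phenyl]methoxy}-2-oxo-2H-pyran-5-carboxylate | COC(=O)C1=COC(=O)C=C1OCc1ccc(OC)cc1OCOC | intermediate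
9 | prenyl bromide (1-bromo-3-methylbut-2-ene) | CC(C)=CCBr | starting material
10 | 5-methylhex-4-en-1-yne | CC(C)=CCC#C | intermediate
11 | (5-methylhex-4-en-1-yn-1-yl)lithium (formed in the flask) | [Li]C#CCC=C(C)C | intermediate
12 | lithium 5-methylhex-4-en-1-yn-1-olate (formed in the flask) | [Li]OC#CCC=C(C)C | intermediate
13 | triisopropyl[(5-methylhex-4-en-1-yn-1-yl)oxy]silane | CC(C)=CCC#CO[Si](C(C)C)(C(C)C)C(C)C | intermediate
14 | methyl 8-{[4-methoxy-2-(methoxymethoxy)phenyl]methoxy}-6-(3-methylbut-2-enyl)-3-oxo-5-(triisopropylsilyloxy)-2-oxabicyclo[2.2.2]octa-5,7-diene-7-carboxylate (racemic, bridgeheads fixed by the bicycle, formed in the flask) | O=C1OC2C(C(=O)OC)=C(OCc3ccc(OC)cc3OCOC)C1C(O[Si](C(C)C)(C(C)C)C(C)C)=C2CC=C(C)C | intermediate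
15 | methyl 2-{[4-methoxy-2-(methoxymethoxy)phenyl]methoxy}-5-(3-methylbut-2-enyl)-4-(triisopropylsilyloxy)benzoate | COC(=O)c1cc(CC=C(C)C)c(O[Si](C(C)C)(C(C)C)C(C)C)cc1OCc1ccc(OC)cc1OCOC | intermediate
16 | lithium 2-[4-methoxy-2-(methoxymethoxy)phenyl]-5-(3-methylbut-2-enyl)-6-(triisopropylsilyloxy)-1-benzofuran-3-olate (formed in the flask) | [Li]Oc1c(-c2ccc(OC)cc2OCOC)oc2cc(O[Si](C(C)C)(C(C)C)C(C)C)c(CC=C(C)C)cc12 | intermediate
17 | 3-methoxy-2-[4-methoxy-2-(methoxymethoxy)phenyl]-5-(3-methylbut-2-enyl)-6-(triisopropylsilyloxy)-1-benzofuran | COc1c(-c2ccc(OC)cc2OCOC)oc2cc(O[Si](C(C)C)(C(C)C)C(C)C)c(CC=C(C)C)cc12 | intermediate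
18 | 5-methoxy-2-[3-methoxy-5-(3-methylbut-2-enyl)-6-(triisopropylsilyloxy)-1-benzofuran-2-yl]phenol | COc1c(-c2ccc(OC)cc2O)oc2cc(O[Si](C(C)C)(C(C)C)C(C)C)c(CC=C(C)C)cc12 | intermediate
19 | 2-(2-hydroxy-4-methoxyphenyl)-3-methoxy-5-(3-methylbut-2-enyl)-1-benzofuran-6-ol | COc1ccc(-c2oc3cc(O)c(CC=C(C)C)cc3c2OC)c(O)c1 | target

Total step count: 10.
Longest linear sequence: 7 steps (steps 2, 3, 4, 7, 8, 9, 10, from 2-hydroxy-4-methoxybenzaldehyde 5).

Steps most likely to fail

Step 7 (the proposed new method). The 4-alkoxy group makes the pyrone a weaker acceptor, so the cycloaddition may be too slow. Silyl migration from oxygen to carbon in the ynol ether, ionisation of the benzylic C–O bond of the pyrone ether, or closure to a four-membered adduct could then take over. The fallback uses known chemistry only and buys ring A instead of building it; it sets out from benzyl alcohol 7 and comes back to the route at benzoate 15. Purchased methyl 2,4-dihydroxybenzoate is brominated para to the 2-hydroxyl (NBS, MeCN, 0 °C) to give methyl 5-bromo-2,4-dihydroxybenzoate F1. The non-chelated 4-hydroxyl is silylated (iPr3SiCl, imidazole, DMF) to give methyl 5-bromo-2-hydroxy-4-(triisopropylsilyloxy)benzoate F2. Mitsunobu etherification of the remaining phenol with 7 (PPh3, DIAD, THF) should give methyl 5-bromo-2-{[4-methoxy-2-(methoxymethoxy)phenyl]methoxy}-4-(triisopropylsilyloxy)benzoate F3. Stille coupling with tributyl(3-methylbut-2-enyl)stannane (Pd(PPh3)4, DMF, 90 °C) then installs the prenyl group and gives 15.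

Step 8. Proton removal may occur at the prenyl methylene or on the rings instead of at the OCH2 group. The oxygen-bearing carbanion may undergo aryl migration ([1,2]-Wittig rearrangement) before it acylates, or the ambident enolate may be methylated on carbon. The fallback forms the C2–C3 bond without base; it sets out from benzoate 15 and comes back at benzofuran 17. iBu2AlH (CH2Cl2, −78 °C) reduces the ester to [2-{[4-methoxy-2-(methoxymethoxy)phenyl]methoxy}-5-(3-methylbut-2-enyl)-4-(triisopropylsilyloxy)phenyl]methanol F4. MnO2 (CH2Cl2, rt) oxidises it to 2-{[4-methoxy-2-(methoxymethoxy)phenyl]methoxy}-5-(3-methylbut-2-enyl)-4-(triisopropylsilyloxy)benzaldehyde F5. Irradiation (Pyrex-filtered mercury lamp, degassed benzene, dilute) should induce δ-hydrogen abstraction from the OCH2 group by the excited aldehyde and closure of the 1,5-biradical (Norrish–Yang-type photocyclisation). This gives 2-[4-methoxy-2-(methoxymethoxy)phenyl]-5-(3-methylbut-2-enyl)-6-(triisopropylsilyloxy)-2,3-dihydro-1-benzofuran-3-ol F6 as a racemic cis/trans mixture, both isomers converging in the next step. Dess–Martin periodinane (CH2Cl2, NaHCO3) gives 2-[4-methoxy-2-(methoxymethoxy)phenyl]-5-(3-methylbut-2-enyl)-6-(triisopropylsilyloxy)-1-benzofuran-3(2H)-one F7. Me2SO4 and K2CO3 in acetone methylate its enol oxygen to give 17.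

Step 6. Oxygen transfer to the acetylide may be incomplete, base may isomerise the skipped enyne, or the ynolate may be silylated on carbon; the volatile alkyne 10 may also be lost on handling. The fallback generates the same ynolate without an alkyne or an oxidation; it sets out from prenyl bromide 9 and comes back at lithium ynolate 12, which is silylated to 13 as in step 6. The lithium enolate of ethyl acetate (LiN(iPr)2, THF, −78 °C) is alkylated with 9 in the presence of DMPU to give ethyl 5-methylhex-4-enoate F8. Two successive enolate brominations (LiN(iPr)2, then BrCF2CF2Br; LiN(SiMe3)2, then BrCF2CF2Br) give ethyl 2-bromo-5-methylhex-4-enoate F9 (racemic) and then ethyl 2,2-dibromo-5-methylhex-4-enoate F10. t-BuLi (4 equiv, THF, −78 → 0 °C) should effect double bromine–lithium exchange and loss of ethoxide, delivering 12.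

Further compounds
F1 | step 7 | methyl 5-bromo-2,4-dihydroxybenzoate | COC(=O)c1cc(Br)c(O)cc1O
F2 | step 7 | methyl 5-bromo-2-hydroxy-4-(triisopropylsilyloxy)benzoate | COC(=O)c1cc(Br)c(O[Si](C(C)C)(C(C)C)C(C)C)cc1O
F3 | step 7 | methyl 5-bromo-2-{[4-methoxy-2-(methoxymethoxy)phenyl]methoxy}-4-(triisopropylsilyloxy)benzoate | COC(=O)c1cc(Br)c(O[Si](C(C)C)(C(C)C)C(C)C)cc1OCc1ccc(OC)cc1OCOC
F4 | step 8 | [2-{[4-methoxy-2-(methoxymethoxy)phenyl]methoxy}-5-(3-methylbut-2-enyl)-4-(triisopropylsilyloxy)phenyl]methanol | OCc1cc(CC=C(C)C)c(O[Si](C(C)C)(C(C)C)C(C)C)cc1OCc1ccc(OC)cc1OCOC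
F5 | step 8 | 2-{[4-methoxy-2-(methoxymethoxy)phenyl]methoxy}-5-(3-methylbut-2-enyl)-4-(triisopropylsilyloxy)benzaldehyde | O=Cc1cc(CC=C(C)C)c(O[Si](C(C)C)(C(C)C)C(C)C)cc1OCc1ccc(OC)cc1OCOC
F6 | step 8 | 2-[4-methoxy-2-(methoxymethoxy)phenyl]-5-(3-methylbut-2-enyl)-6-(triisopropylsilyloxy)-2,3-dihydro-1-benzofuran-3-ol (racemic, cis/trans mixture) | OC1C(c2ccc(OC)cc2OCOC)Oc2cc(O[Si](C(C)C)(C(C)C)C(C)C)c(CC=C(C)C)cc21
F7 | step 8 | 2-[4-methoxy-2-(methoxymethoxy)phenyl]-5-(3-methylbut-2-enyl)-6-(triisopropylsilyloxy)-1-benzofuran-3(2H)-one (racemic) | O=C1C(c2ccc(OC)cc2OCOC)Oc2cc(O[Si](C(C)C)(C(C)C)C(C)C)c(CC=C(C)C)cc21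
F8 | step 6 | ethyl 5-methylhex-4-enoate | CCOC(=O)CCC=C(C)C
F9 | step 6 | ethyl 2-bromo-5-methylhex-4-enoate (racemic) | CCOC(=O)C(Br)CC=C(C)C
F10 | step 6 | ethyl 2,2-dibromo-5-methylhex-4-enoate | CCOC(=O)C(Br)(Br)CC=C(C)C
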